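## Retrosynthetic overview
1. The target comes from its phenol acetate, which comes from a 19-membered macrolactone triene-ol by one anodic Br⁺ cascade. The cascade first closes the tetrahydropyran (THP) by anti-bromoetherification of the Z-C10=C11 alkene with the tertiary C15-OH, then forms the cyclohexene (transannular C2–C7 bond, C6–Br, all-E chair–chair).
2. The macrolactone comes from macro-RCM (C2=C3) of the 4-acetoxy-3-allylbenzoate of a diene-diol. That ester comes from Yamaguchi esterification of the hindered secondary C14-OH.
3. The diene-diol comes from cross-metathesis (C6=C7) of a methallyl diol with 2-methyl-1,5-hexadiene. The methallyl diol comes from Ni cross-electrophile coupling of a bromo-hydroxy-ester (from (S)-α-hydroxy-γ-butyrolactone, the only chiral-pool stereocentre, C14) with a Z-vinyl iodide (from 2-butyn-1-ol), followed by MeMgBr.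
4. Ring order: the arene is bought; the macrolactone is formed by esterification then RCM; the THP and then the cyclohexene both form in the electrochemical step.

Assumption: (S)-α-hydroxy-γ-butyrolactone and 3-allyl-4-hydroxybenzoic acid are purchased; other reagents are standard catalogue items.

## Route

**Step 1**
Reactants: 1, 2-butyn-1-ol
Product: 2, (Z)-3-iodobut-2-en-1-ol
Conditions: Red-Al, Et2O, 0 °C; then EtOAc; then I2, –78 °C
Reagents that add atoms: iodine, II
Why: Trans-hydroalumination of a propargylic alcohol through an oxa-aluminacycle puts Al, and after iodinolysis I, cis to CH2OH; this Z geometry later fixes C10 relative to C11.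

**Step 2**
Reactants: 2
Product: 3, (Z)-1-bromo-3-iodobut-2-ene
Conditions: PPh3, CBr4, CH2Cl2, 0 °C; use immediately
Reagents that add atoms: carbon tetrabromide, BrC(Br)(Br)Br
Why: Appel bromination of a primary allylic alcohol, which leaves the alkene geometry and vinyl iodide untouched.

**Step 3**
Reactants: 3; 4, methallylmagnesium chloride
Product: 5, (Z)-6-iodo-2-methylhepta-1,5-diene
Conditions: 4 (1.3 equiv), CuI (10 mol %), THF, –40 °C
Reagents that add atoms: none (the methallyl group comes from 4)
Why: Cu-catalysed SN2 allyl–allyl coupling at the primary allylic bromide installs C8–C9 and the 1,1-disubstituted alkene (C7=C6) for later metathesis.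

**Step 4**
Reactants: 6, (S)-α-hydroxy-γ-butyrolactone
Product: 7, methyl (S)-4-bromo-2-hydroxybutanoate
Conditions: AcBr, MeOH, 0 °C → 50 °C
Reagents that add atoms: acetyl bromide, CC(=O)Br (supplies Br); methanol, CO (supplies OMe)
Why: HBr/MeOH opens the lactone by SN2 at the primary C–O carbon and esterifies; C14 is not touched and stays (S).

**Step 5**
Reactants: 7; 5
Product: 8, methyl (2S,5Z)-2-hydroxy-5,9-dimethyldeca-5,9-dienoate
Conditions: 7 (1.5 equiv), 5 (1 equiv), NiBr2·diglyme (10 mol %), dtbbpy (10 mol %), Zn (3 equiv), NaI (0.5 equiv), DMA, 25 °C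
Reagents that add atoms: none
Why: Ni-catalysed cross-electrophile coupling of a primary alkyl bromide with a vinyl iodide forms C11–C12 with retention of the Z alkene; the free α-OH is tolerated and no new stereocentre is formed.

**Step 6**
Reactants: 8
Product: 9, (3S,6Z)-2,6,10-trimethylundeca-6,10-diene-2,3-diol
Conditions: MeMgBr (5 equiv), THF, –78 → 0 °C
Reagents that add atoms: methylmagnesium bromide, C[Mg]Br
Why: Double Grignard addition converts the methyl ester into the C15 dimethyl carbinol; the Mg alkoxide of the α-OH protects C14 from epimerisation.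

**Step 7**
Reactants: 9; 10, 2-methyl-1,5-hexadiene
Product: 11, (3S,6Z,10E)-2,6,10,14-tetramethylpentadeca-6,10,14-triene-2,3-diol
Conditions: 10 (6 equiv), Hoveyda–Grubbs II (5 mol %), CH2Cl2, 40 °C, N2 sweep
Reagents that add atoms: none (ethylene is lost)
Why: Cross-metathesis of a slowly homodimerising 1,1-disubstituted alkene with an excess of the terminal alkene of 10 gives the thermodynamic E-trisubstituted C6=C7, while the isopropenyl end of 10 stays unreacted.

**Step 8**
Reactants: 12, 3-allyl-4-hydroxybenzoic acid
Product: 13, 4-acetoxy-3-allylbenzoic acid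
Conditions: Ac2O, pyridine, DMAP (cat.), 0 °C → rt; then aq. HCl
Reagents that add atoms: acetic anhydride, CC(=O)OC(C)=O
Why: Acetylation protects the phenol against Br⁺ and acylation; the acid workup hydrolyses the mixed anhydride.

**Step 9**
Reactants: 11; 13
Product: 14, (3S,6Z,10E)-2-hydroxy-2,6,10,14-tetramethylpentadeca-6,10,14-trien-3-yl 4-acetoxy-3-allylbenzoate
Conditions: 2,4,6-Cl3C6H2COCl, Et3N, THF, rt; then 11, DMAP, toluene, 50 °C
Reagents that add atoms: none
Why: Yamaguchi esterification acylates the secondary C14-OH and not the tertiary C15-OH, and C14 keeps its (S) configuration.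

**Step 10**
Reactants: 14
Product: 15, 19-membered macrolactone (2E,6E,10Z)-triene with a free tertiary C15-OH
Conditions: Hoveyda–Grubbs II (10 mol %), CH2Cl2 (2 mM, slow addition), 40 °C, N2 sweep
Reagents that add atoms: none (ethylene is lost)
Why: Macro-RCM between the 1,1-disubstituted and the allyl-arene termini forms the trisubstituted C2=C3; the 19-membered ring should favour the E alkene thermodynamically, which is needed for the chair cyclisation.

**Step 11**
Reactants: 15
Product: 16, O-acetyl derivative of the target
Conditions: nBu4NBr (3 equiv), 2,6-di-tert-butylpyridine (2 equiv), HFIP/CH2Cl2 (1:4), undivided cell, graphite(+)/Pt(–), 3 mA, 0 °C, 4.4 F/mol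
Reagents that add atoms: tetrabutylammonium bromide, CCCC[N+](CCCC)(CCCC)CCCC.[Br-]
Why: Proposed new method: anodic oxidation of Br⁻ delivers Br⁺ to the Z-C10=C11 alkene, and the tertiary C15-OH captures the bromonium anti in a 6-exo chair with C14-OCOAr equatorial and the smaller Me axial, giving (10R,11R) in line with the C14 (S) centre. A second Br⁺ then forms the C6=C7 bromonium, which the C2=C3 alkene attacks anti through an all-E chair–chair transition state, creating C2–C7 (6-Br equatorial, 7-Me axial, 2-CH2Ar equatorial) and a C3 cation that loses H-4 to give Δ3,4; the macrocycle conformation, anchored by the THP, ester and arene, is expected to select the face and hence the absolute configuration of C2/C6/C7. Closest known reactions are Br⁺-induced cation–olefin polyene cyclisation of geranyl arenes and electrochemical bromoetherification, but not as a transannular macrolactone cascade.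

**Step 12**
Reactants: 16
Product: 17, target
Conditions: K2CO3 (0.2 equiv), MeOH/THF, 0 °C, 30 min
Reagents that add atoms: none
Why: Phenyl acetate methanolysis is far faster than cleavage of the hindered alkyl benzoate or E2 of the secondary bromides; no stereocentre is affected.

## Compound list
1 | 2-butyn-1-ol | CC#CCO | starting material
2 | (Z)-3-iodobut-2-en-1-ol | C/C(I)=C/CO | intermediate
3 | (Z)-1-bromo-3-iodobut-2-ene | C/C(I)=C/CBr | intermediate
4 | methallylmagnesium chloride | C=C(C)C[Mg]Cl | starting material
5 | (Z)-6-iodo-2-methylhepta-1,5-diene | C=C(C)CC/C=C(/C)I | intermediate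
6 | (S)-α-hydroxy-γ-butyrolactone | O[C@H]1CCOC1=O | starting material
7 | methyl (S)-4-bromo-2-hydroxybutanoate | COC(=O)[C@@H](O)CCBr | intermediate
8 | methyl (2S,5Z)-2-hydroxy-5,9-dimethyldeca-5,9-dienoate | COC(=O)[C@@H](O)CC/C(C)=C\CCC(C)=C | intermediate
9 | (3S,6Z)-2,6,10-trimethylundeca-6,10-diene-2,3-diol | CC(C)(O)[C@@H](O)CC/C(C)=C\CCC(C)=C | intermediate
10 | 2-methyl-1,5-hexadiene | C=CCCC(C)=C | starting material
11 | (3S,6Z,10E)-2,6,10,14-tetramethylpentadeca-6,10,14-triene-2,3-diol | C=C(C)CC/C=C(\C)CC/C=C(/C)CC[C@H](O)C(C)(C)O | intermediate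
12 | 3-allyl-4-hydroxybenzoic acid | C=CCc1cc(C(=O)O)ccc1O | starting material
13 | 4-acetoxy-3-allylbenzoic acid | C=CCc1cc(C(=O)O)ccc1OC(C)=O | intermediate
14 | ester of 11 (C14-OH) with 13 | C=C(C)CC/C=C(\C)CC/C=C(/C)CC[C@H](OC(=O)c1ccc(OC(C)=O)c(CC=C)c1)C(C)(C)O | intermediate
15 | 19-membered macrolactone triene-ol (aryl acetate) | O=C1O[C@H](C(C)(C)O)CC/C(C)=C\CC/C(C)=C/CC/C(C)=C/Cc2cc1ccc2OC(C)=O | intermediate
16 | O-acetyl derivative of the target | CC1=CC[C@H](Br)[C@@]2(C)CC[C@@H](Br)[C@@]3(C)CC[C@H](OC(=O)c4ccc(OC(C)=O)c(c4)C[C@H]12)C(C)(C)O3 | intermediate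
17 | target | CC1=CC[C@H](Br)[C@@]2(C)CC[C@@H](Br)[C@@]3(C)CC[C@H](OC(=O)c4ccc(O)c(c4)C[C@H]12)C(C)(C)O3 | target

## Summary
Total steps: 12. Longest linear sequence: 10 steps (2-butyn-1-ol → 2 → 3 → 5 → 8 → 9 → 11 → 14 → 15 → 16 → 17).

**Three steps most likely to fail**
1. **Step 11 (proposed new step, electrochemical double cascade).** The risks are the order of bromonium events, weak facial bias from a 19-membered ring, and exocyclic versus endocyclic alkene formation.
   - Fallback (known chemistry): build the THP early on 9 (TBS on C14-OH, NBS bromoetherification), then do CM and CM with methyl 3-allyl-4-acetoxybenzoate to make the acyclic geranyl-arene. Cyclise with BDSB (Et2SBr·SbCl5Br), separate the ring diastereomers, and close the ring by Yamaguchi macrolactonisation.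
2. **Step 10 (macro-RCM).** The risks are a low E/Z ratio and oligomerisation.
   - Fallback: intermolecular CM of 11 with methyl 3-allyl-4-acetoxybenzoate, Me3SnOH cleavage of the methyl ester, then Yamaguchi macrolactonisation at C14-OH, so the ring is closed by an ester bond instead of an alkene.
3. **Step 5 (Ni cross-electrophile coupling).** The risks are loss of Z geometry and interference from the free α-OH.
   - Fallback: silylate the α-OH of 7, make the alkylzinc bromide (Zn, LiCl), couple it with 5 under Negishi conditions (Pd-PEPPSI-IPr), and remove the silyl group after the Grignard step.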